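The 2,2-dimethylchroman is opened at its aryl ether O–C(CH3)2 bond and, in the same operation, at the adjacent CH2–CH2 bond. In the forward sense an ortho-quinone methide, released from the Mannich base of the symmetric 4-hydroxy-2,6-bis(methoxymethoxy)acetophenone, is captured by isobutene in a hetero-Diels–Alder reaction that builds the whole pyran ring in one operation. The step exploits the phenolic oxygen para to the acyl carbon of ring A, the ring carbon next to it and the gem-dimethyl carbon, which marks the ring as an isobutene adduct. Aldol condensation with the prenylated ring B aldehyde, chemoselective enone hydrogenation and acetal cleavage complete the dihydrochalcone.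

Key step: step 5

Remark on the chemistry: the target has no stereocenter; the only stereo element on the route is the E double bond of chalcone 12, which step 9 removes.

Step 1
Reactants: 1 1-(2,4,6-trihydroxyphenyl)ethanone
Product: 2 1-[4-(benzyloxy)-2,6-dihydroxyphenyl]ethanone
Conditions: BnBr (1.0 equiv), K2CO3 (1.0 equiv), DMF, 0 °C to rt
Reagents that add atoms: benzyl bromide, BrCc1ccccc1
Why: Williamson ether synthesis, in which the 4-OH (para to the acetyl group and not hydrogen-bonded to the carbonyl) is the most acidic and most nucleophilic hydroxyl, so one equivalent of base and benzyl bromide should alkylate it selectively.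

Step 2
Reactants: 2 1-[4-(benzyloxy)-2,6-dihydroxyphenyl]ethanone
Product: 3 1-[4-(benzyloxy)-2,6-bis(methoxymethoxy)phenyl]ethanone
Conditions: NaH (2.2 equiv), MOMCl (2.5 equiv), DMF, 0 °C to rt
Reagents that add atoms: chloromethyl methyl ether, COCCl
Why: Williamson-type O-alkylation of the two sodium phenoxides with the reactive α-chloro ether should cap both chelated hydroxyls as MOM acetals, the benzyl ether being inert to NaH.

Step 3
Reactants: 3 1-[4-(benzyloxy)-2,6-bis(methoxymethoxy)phenyl]ethanone
Product: 4 1-[4-hydroxy-2,6-bis(methoxymethoxy)phenyl]ethanone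
Conditions: H2 (1 atm), 10% Pd/C (palladium on carbon), EtOAc, rt
Reagents that add atoms: none
Why: Catalytic hydrogenolysis of the benzyl aryl ether should free the 4-OH alone, since MOM acetals and the hindered aryl ketone are not attacked under one atmosphere of hydrogen in a neutral solvent.

Step 4
Reactants: 4 1-[4-hydroxy-2,6-bis(methoxymethoxy)phenyl]ethanone
Product: 5 1-[3-[(dimethylamino)methyl]-4-hydroxy-2,6-bis(methoxymethoxy)phenyl]ethanone
Conditions: Me2NH (40% aq, 1.1 equiv), CH2O (37% aq, 1.0 equiv), EtOH, rt
Reagents that add atoms: formaldehyde, C=O; dimethylamine, CNC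
Why: Phenol Mannich reaction, in which the iminium ion from formaldehyde and dimethylamine should attack a position ortho to the free hydroxyl, and because the two ortho positions are equivalent by symmetry one equivalent should give a single mono-aminomethyl compound.

Step 5
Reactants: 5 1-[3-[(dimethylamino)methyl]-4-hydroxy-2,6-bis(methoxymethoxy)phenyl]ethanone; 6 2-methylpropene (isobutene)
Product: 8 1-[5,7-bis(methoxymethoxy)-2,2-dimethyl-3,4-dihydro-2H-chromen-6-yl]ethanone, via ortho-quinone methide 7 (not isolated)
Conditions: isobutene (about 20 equiv), toluene, steel autoclave, 150 °C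
Reagents that add atoms: none
Why: Heating the Mannich base should expel dimethylamine from its phenoxide–ammonium zwitterion (a retro-Mannich, E1cB-type elimination) and unmask ortho-quinone methide 7, whose exocyclic methylene is an electron-poor 1-oxadiene terminus activated further by the vinylogous acetyl group. Isobutene then adds in an inverse-electron-demand hetero-Diels–Alder reaction, the closest known reaction type being the capture of phenol- and acylphloroglucinol-derived ortho-quinone methides by 1,1-disubstituted alkenes to give 2,2-disubstituted chromans. The dihydropyran ring closes by an intermolecular, asynchronous [4+2] cycloaddition in which the benzylic CH2–CH2 bond leads and the O–C(CH3)2 bond follows, with re-aromatisation of ring A as the driving force. No stereocenter is created, since the new quaternary carbon carries two methyl groups. The step needs regioselectivity in two senses: oxygen must bond to the tertiary alkene carbon, which the developing tertiary carbocation character in the transition state dictates, and only the oxygen para to the acetyl group may enter the ring, which is secured because it is the sole free hydroxyl (the 2- and 6-oxygens are MOM ethers and the two ortho carbons are equivalent). Self-condensation of 7 is the competing path and is held back by the large excess of isobutene and by the absence of any other alkene or nucleophilic phenol, ring B being attached only afterwards.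

Step 6
Reactants: 9 3-bromo-4,5-dihydroxybenzaldehyde
Product: 10 3-bromo-5-hydroxy-4-methoxybenzaldehyde
Conditions: MeI (1.05 equiv), Li2CO3 (1.1 equiv), DMF, 40 °C
Reagents that add atoms: iodomethane, CI
Why: Regioselective Williamson methylation, in which the hydroxyl para to the formyl group and ortho to bromine is the more acidic one, so the weak base should generate and methylate only that phenoxide, as in the known 4-O-alkylation of 3,4-dihydroxybenzaldehydes.

Step 7
Reactants: 10 3-bromo-5-hydroxy-4-methoxybenzaldehyde
Product: 11 3-hydroxy-4-methoxy-5-(3-methylbut-2-en-1-yl)benzaldehyde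
Conditions: tributyl(3-methylbut-2-en-1-yl)stannane (1.3 equiv), Pd(PPh3)4 (5 mol%), DMF, 100 °C
Reagents that add atoms: tributyl(3-methylbut-2-en-1-yl)stannane, CCCC[Sn](CCCC)(CCCC)CC=C(C)C
Why: Stille cross-coupling of the aryl bromide with the prenylstannane should deliver the linear prenyl arene, the neutral conditions tolerating the free phenol and the aldehyde.

Step 8
Reactants: 8 1-[5,7-bis(methoxymethoxy)-2,2-dimethyl-3,4-dihydro-2H-chromen-6-yl]ethanone; 11 3-hydroxy-4-methoxy-5-(3-methylbut-2-en-1-yl)benzaldehyde
Product: 12 (E)-1-[5,7-bis(methoxymethoxy)-2,2-dimethyl-3,4-dihydro-2H-chromen-6-yl]-3-[3-hydroxy-4-methoxy-5-(3-methylbut-2-en-1-yl)phenyl]prop-2-en-1-one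
Conditions: KOH (excess), EtOH/H2O, rt
Reagents that add atoms: none
Why: Claisen–Schmidt (crossed aldol) condensation, in which the methyl ketone enolate should add to the non-enolisable aldehyde and lose water to give the thermodynamically favoured E enone, the meta-phenoxide of 11 not being conjugated with the formyl group and the MOM ethers preventing flavanone formation.

Step 9
Reactants: 12 (E)-1-[5,7-bis(methoxymethoxy)-2,2-dimethyl-3,4-dihydro-2H-chromen-6-yl]-3-[3-hydroxy-4-methoxy-5-(3-methylbut-2-en-1-yl)phenyl]prop-2-en-1-one
Product: 13 1-[5,7-bis(methoxymethoxy)-2,2-dimethyl-3,4-dihydro-2H-chromen-6-yl]-3-[3-hydroxy-4-methoxy-5-(3-methylbut-2-en-1-yl)phenyl]propan-1-one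
Conditions: H2 (1 atm), RhCl(PPh3)3 (10 mol%), benzene/EtOH 1:1, rt
Reagents that add atoms: none
Why: Homogeneous hydrogenation with RhCl(PPh3)3 (Wilkinson's catalyst) should discriminate on steric grounds, saturating the 1,2-disubstituted enone double bond while leaving the trisubstituted prenyl alkene, the ketone and the MOM acetals untouched.

Step 10
Reactants: 13 1-[5,7-bis(methoxymethoxy)-2,2-dimethyl-3,4-dihydro-2H-chromen-6-yl]-3-[3-hydroxy-4-methoxy-5-(3-methylbut-2-en-1-yl)phenyl]propan-1-one
Product: 14 1-(5,7-dihydroxy-2,2-dimethyl-3,4-dihydro-2H-chromen-6-yl)-3-[3-hydroxy-4-methoxy-5-(3-methylbut-2-en-1-yl)phenyl]propan-1-one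
Conditions: HCl (3 M aq)/MeOH, rt to 40 °C
Reagents that add atoms: none
Why: Acid-catalysed acetal exchange with methanol should remove both MOM groups, assisted by the ortho carbonyl, under conditions mild enough to spare the prenyl group (which has no ortho hydroxyl to cyclise onto), the aryl methyl ether and the chroman ether.

Compound list

1 | 1-(2,4,6-trihydroxyphenyl)ethanone (2',4',6'-trihydroxyacetophenone) | CC(=O)c1c(O)cc(O)cc1O | starting material
2 | 1-[4-(benzyloxy)-2,6-dihydroxyphenyl]ethanone | CC(=O)c1c(O)cc(OCc2ccccc2)cc1O | intermediate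
3 | 1-[4-(benzyloxy)-2,6-bis(methoxymethoxy)phenyl]ethanone | CC(=O)c1c(OCOC)cc(OCc2ccccc2)cc1OCOC | intermediate
4 | 1-[4-hydroxy-2,6-bis(methoxymethoxy)phenyl]ethanone | CC(=O)c1c(OCOC)cc(O)cc1OCOC | intermediate
5 | 1-[3-[(dimethylamino)methyl]-4-hydroxy-2,6-bis(methoxymethoxy)phenyl]ethanone | CC(=O)c1c(OCOC)cc(O)c(CN(C)C)c1OCOC | intermediate
6 | 2-methylpropene (isobutene) | CC(C)=C | starting material
7 | 4-acetyl-3,5-bis(methoxymethoxy)-6-methylidenecyclohexa-2,4-dien-1-one (ortho-quinone methide) | CC(=O)C1=C(OCOC)C(=C)C(=O)C=C1OCOC | intermediate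
8 | 1-[5,7-bis(methoxymethoxy)-2,2-dimethyl-3,4-dihydro-2H-chromen-6-yl]ethanone | CC(=O)c1c(OCOC)cc2c(c1OCOC)CCC(C)(C)O2 | intermediate
9 | 3-bromo-4,5-dihydroxybenzaldehyde | O=Cc1cc(O)c(O)c(Br)c1 | starting material
10 | 3-bromo-5-hydroxy-4-methoxybenzaldehyde | COc1c(O)cc(C=O)cc1Br | intermediate
11 | 3-hydroxy-4-methoxy-5-(3-methylbut-2-en-1-yl)benzaldehyde | COc1c(O)cc(C=O)cc1CC=C(C)C | intermediate
12 | (E)-1-[5,7-bis(methoxymethoxy)-2,2-dimethyl-3,4-dihydro-2H-chromen-6-yl]-3-[3-hydroxy-4-methoxy-5-(3-methylbut-2-en-1-yl)phenyl]prop-2-en-1-one | COc1c(O)cc(/C=C/C(=O)c2c(OCOC)cc3c(c2OCOC)CCC(C)(C)O3)cc1CC=C(C)C | intermediate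
13 | 1-[5,7-bis(methoxymethoxy)-2,2-dimethyl-3,4-dihydro-2H-chromen-6-yl]-3-[3-hydroxy-4-methoxy-5-(3-methylbut-2-en-1-yl)phenyl]propan-1-one | COc1c(O)cc(CCC(=O)c2c(OCOC)cc3c(c2OCOC)CCC(C)(C)O3)cc1CC=C(C)C | intermediate
14 | 1-(5,7-dihydroxy-2,2-dimethyl-3,4-dihydro-2H-chromen-6-yl)-3-[3-hydroxy-4-methoxy-5-(3-methylbut-2-en-1-yl)phenyl]propan-1-one | COc1c(O)cc(CCC(=O)c2c(O)cc3c(c2O)CCC(C)(C)O3)cc1CC=C(C)C | target

Total step count: 10
Longest linear sequence: 8 steps (steps 1, 2, 3, 4, 5, 8, 9, 10)

Steps most likely to fail

Step 5. The quinone methide may be released too slowly at a temperature the substrate tolerates. Once formed, it may also be consumed by self-cycloaddition, oligomerisation or re-addition of dimethylamine faster than by the unactivated alkene. The fallback builds the same ring by aryl propargyl ether rearrangement. It sets out from 4, which is O-alkylated with 3-chloro-3-methylbut-1-yne (K2CO3, KI catalytic, acetone, reflux) to give 1-[2,6-bis(methoxymethoxy)-4-[(2-methylbut-3-yn-2-yl)oxy]phenyl]ethanone F1. Heating F1 in N,N-diethylaniline at about 180 °C should trigger aromatic Claisen rearrangement onto either of the two equivalent ortho carbons, a 1,5-hydrogen shift and oxa-6π electrocyclisation, giving 1-[5,7-bis(methoxymethoxy)-2,2-dimethyl-2H-chromen-6-yl]ethanone F2. Hydrogenation of the chromene double bond (H2, palladium on carbon, EtOAc) then returns to the route at 8.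

Step 9. The hydrogenation may stall at the hindered, twisted enone, or on forcing may begin to saturate the prenyl alkene as well. The fallback changes the order of events so that no second alkene is present during the reduction. It sets out from 8 and 10, which are condensed (KOH, EtOH/H2O) to (E)-3-(3-bromo-5-hydroxy-4-methoxyphenyl)-1-[5,7-bis(methoxymethoxy)-2,2-dimethyl-3,4-dihydro-2H-chromen-6-yl]prop-2-en-1-one F3. Hydrogenation with RhCl(PPh3)3, to which the aryl bromide is inert, should give 3-(3-bromo-5-hydroxy-4-methoxyphenyl)-1-[5,7-bis(methoxymethoxy)-2,2-dimethyl-3,4-dihydro-2H-chromen-6-yl]propan-1-one F4. Stille coupling of F4 with tributyl(3-methylbut-2-en-1-yl)stannane (Pd(PPh3)4, DMF, 100 °C) returns to the route at 13.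

Step 7. Allylic transposition during transmetalation may couple the prenyl unit through its tertiary carbon, and the free phenol may cause protodestannylation. The fallback removes the regiochemical question by installing a symmetrical allyl terminus first. It sets out from 10, which is coupled with allyltributylstannane (Pd(PPh3)4, DMF, 90 °C) to give 3-hydroxy-4-methoxy-5-(prop-2-en-1-yl)benzaldehyde F5. Cross-metathesis of F5 with excess 2-methylbut-2-ene (second-generation Grubbs catalyst, CH2Cl2, 40 °C) returns to the route at 11.

Further compounds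

F1 | step 5 | 1-[2,6-bis(methoxymethoxy)-4-[(2-methylbut-3-yn-2-yl)oxy]phenyl]ethanone | CC(=O)c1c(OCOC)cc(OC(C)(C)C#C)cc1OCOC
F2 | step 5 | 1-[5,7-bis(methoxymethoxy)-2,2-dimethyl-2H-chromen-6-yl]ethanone | CC(=O)c1c(OCOC)cc2c(c1OCOC)C=CC(C)(C)O2
F3 | step 9 | (E)-3-(3-bromo-5-hydroxy-4-methoxyphenyl)-1-[5,7-bis(methoxymethoxy)-2,2-dimethyl-3,4-dihydro-2H-chromen-6-yl]prop-2-en-1-one | COc1c(O)cc(/C=C/C(=O)c2c(OCOC)cc3c(c2OCOC)CCC(C)(C)O3)cc1Br
F4 | step 9 | 3-(3-bromo-5-hydroxy-4-methoxyphenyl)-1-[5,7-bis(methoxymethoxy)-2,2-dimethyl-3,4-dihydro-2H-chromen-6-yl]propan-1-one | COc1c(O)cc(CCC(=O)c2c(OCOC)cc3c(c2OCOC)CCC(C)(C)O3)cc1Br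
F5 | step 7 | 3-hydroxy-4-methoxy-5-(prop-2-en-1-yl)benzaldehyde | COc1c(O)cc(C=O)cc1CC=C
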